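**Retrosynthetic overview**

1. Target 16 ← 15 (aryl MOM ethers removed last) ← 14 (acetylation of the C2 hydroxyl) ← 13 (selective hydrolysis of the vinylogous MOM ester); these are protecting-group moves made only after the quinone ring exists.
2. The quinone ring of 13 (C1=O, C2–O, C3–Ar, C4=O, C5–H, C6–Ar) is cut at C4–C5 and C6–C1: an anionic [4+2] annulation joins sulfonyl isotetronate 7 (lactone C=O → C1, enol-ether carbon → C2, aryl carbon → C3, sulfonyl-bearing C5 → C4) to 1-aryl vinyl sulfone 11 (CH2 → C5, aryl carbon → C6), and both sulfonyl groups leave as sulfinate.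
3. Enabling feature: the C1(=O)–C2(O)=C3(Ar)–C4(=O) half of the quinone ring has the atom pattern of a 4-aryl-3-oxyfuran-2(5H)-one. The other half is C5, the only ring carbon bearing hydrogen, next to C6, which bears an aryl group and no heteroatom; C6 can therefore carry a sulfonyl group that leaves with a C5 hydrogen and sets the quinone oxidation level without an oxidant.
4. 7 ← 4-hydroxyphenylpyruvic acid 1 + formaldehyde (aldol–lactonisation, MOM protection, C5 sulfenylation, oxidation); 11 ← aryl bromide 8 + methyl phenyl sulfone (Pd-catalysed α-arylation, Mannich methylenation).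
5. Ring order: butenolide ring first (step 1), quinone ring second (step 7), with the butenolide ring opened in the same operation; the two outer arene rings are bought.

Key step: step 7

Remark: the target has no stereocentre; every stereocentre that appears in an intermediate (2, 5, 6, 7, 10, 12) is formed as the racemate (6 as a diastereomer mixture) and is destroyed later.

**Route**

Step 1
Reactants: 1 4-hydroxyphenylpyruvic acid
Product: 3 3-hydroxy-4-(4-hydroxyphenyl)furan-2(5H)-one, via aldol adduct 2 (not isolated)
Conditions: 37% aq. HCHO (1.1 equiv), K2CO3 (1.5 equiv), H2O, rt; then conc. HCl to pH 1, rt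
Reagents that add atoms: formaldehyde, C=O
Why: Aldol addition of the benzylic enolate of the arylpyruvate to formaldehyde followed by acid-induced lactonisation and enolisation (aldol–lactonisation route to isotetronic acids); the carbon nucleophile should react with formaldehyde far faster than the phenolate at room temperature, and the stereocentre of 2 is lost on enolisation.

Step 2
Reactants: 3 3-hydroxy-4-(4-hydroxyphenyl)furan-2(5H)-one
Product: 4 3-(methoxymethoxy)-4-[4-(methoxymethoxy)phenyl]furan-2(5H)-one
Conditions: MOMCl (2.5 equiv), i-Pr2NEt (3 equiv), CH2Cl2, 0 °C → rt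
Reagents that add atoms: chloromethyl methyl ether, COCCl
Why: O-alkylation (Williamson-type acetal formation) of both the acidic enol hydroxyl and the phenol by the highly electrophilic chloromethyl ether; C3 is fully substituted, so only O-alkylation is open.

Step 3
Reactants: 4 3-(methoxymethoxy)-4-[4-(methoxymethoxy)phenyl]furan-2(5H)-one
Product: 5 3-(methoxymethoxy)-4-[4-(methoxymethoxy)phenyl]-5-(phenylsulfanyl)furan-2(5H)-one (racemic)
Conditions: LiN(SiMe3)2 (2.1 equiv), THF, −78 °C; PhSSPh (1.05 equiv), −78 → −20 °C; AcOH (2.1 equiv)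
Reagents that add atoms: diphenyl disulfide, c1ccc(SSc2ccccc2)cc1
Why: γ-Deprotonation gives the furanolate (dienolate), which is sulfenylated by the disulfide at C5 (enolate sulfenylation), the position that restores the aryl-conjugated butenolide since C3 is fully substituted; the second equivalent of base stores the more acidic product as its anion against a second sulfenylation, and the new C5 stereocentre is formed as the racemate.

Step 4
Reactants: 5 3-(methoxymethoxy)-4-[4-(methoxymethoxy)phenyl]-5-(phenylsulfanyl)furan-2(5H)-one
Product: 7 3-(methoxymethoxy)-4-[4-(methoxymethoxy)phenyl]-5-(phenylsulfonyl)furan-2(5H)-one (racemic), via sulfoxide 6 (not isolated)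
Conditions: mCPBA (2.2 equiv), CH2Cl2, 0 °C → rt
Reagents that add atoms: 3-chloroperoxybenzoic acid, O=C(OO)c1cccc(Cl)c1
Why: Stepwise S-oxidation by the peracid (sulfide to sulfoxide to sulfone), which should be much faster than epoxidation of the tetrasubstituted, ester-conjugated C3=C4 bond.

Step 5
Reactants: 8 1-bromo-4-(methoxymethoxy)benzene
Product: 9 1-(methoxymethoxy)-4-[(phenylsulfonyl)methyl]benzene
Conditions: PhSO2Me (1.5 equiv), Pd(OAc)2 (5 mol %), 2-[2-(dicyclohexylphosphino)phenyl]-1-methyl-1H-indole (10 mol %), LiOt-Bu (3 equiv), toluene, 110 °C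
Reagents that add atoms: methyl phenyl sulfone, CS(=O)(=O)c1ccccc1
Why: Palladium-catalysed α-arylation of a methyl sulfone with an aryl bromide (oxidative addition, transmetallation with the lithiated sulfone, reductive elimination); the bulky electron-rich phosphine and storage of the product as its anion should disfavour a second arylation, and the MOM ether is inert to the basic medium.

Step 6
Reactants: 9 1-(methoxymethoxy)-4-[(phenylsulfonyl)methyl]benzene
Product: 11 1-(methoxymethoxy)-4-[1-(phenylsulfonyl)ethenyl]benzene, via Mannich base 10 (not isolated)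
Conditions: Me2NCH2NMe2 (3 equiv), Ac2O (4 equiv), DMF, 60 °C
Reagents that add atoms: N,N,N',N'-tetramethylmethanediamine, CN(C)CN(C)C
Why: Mannich-type α-methylenation of a benzyl sulfone: the iminium acetate made in the flask aminomethylates the acidic benzylic position, and the Mannich base, N-acylated by the anhydride, loses the amine as its acetamide by E1cB elimination.

Step 7
Reactants: 7 3-(methoxymethoxy)-4-[4-(methoxymethoxy)phenyl]-5-(phenylsulfonyl)furan-2(5H)-one; 11 1-(methoxymethoxy)-4-[1-(phenylsulfonyl)ethenyl]benzene
Product: 13 2-(methoxymethoxy)-3,6-bis[4-(methoxymethoxy)phenyl]cyclohexa-2,5-diene-1,4-dione, via sulfonyl dihydroquinone 12 (not isolated)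
Conditions: 7, LiOt-Bu (2.5 equiv), THF, −78 °C; then 11 (1.1 equiv), −78 °C → rt; pH 7 phosphate buffer, rapid extraction
Reagents that add atoms: none
Why: Proposed new method: deprotonation of 7 at the sulfonyl-bearing C5 should give a furanolate that adds through C5 to the CH2 terminus of 11 (Michael addition), the tertiary α-sulfonyl benzylic carbanion so formed should attack the lactone carbonyl (Dieckmann-type acylation, 6-exo-trig closure of the new carbocycle), and collapse of the bridged alkoxide with loss of benzenesulfinate from the former C5 should give dione 12, whose CH2 group is then deprotonated with loss of the second sulfinate from the neighbouring carbon (E1cB) to give quinone 13. The closest known reaction type is the Hauser–Kraus annulation of 3-sulfonylphthalide anions with Michael acceptors; neither a monocyclic sulfonyl butenolide donor nor a 1-aryl vinyl sulfone acceptor, whose sulfonyl group is used as a leaving group, has been shown in it. The selectivity needed is regiochemical and is secured by polarity: the donor can lead on to a ring only through C5 (C3 is fully substituted and any adduct there can revert) and the acceptor is attacked only at CH2, so the lactone carbonyl must end between the oxygenated carbon and the new aryl-bearing carbon, and the former C5 between the other aryl-bearing carbon and the CH. Because the sulfonyl-bearing ring carbon of 12 has no hydrogen, 12 cannot tautomerise to a sulfonyl hydroquinone and can only go on to the quinone. No stereocentre survives: the single stereocentre of 12 is formed as the racemate and is destroyed by the elimination. Neutral work-up and quick removal of PhSO2Li should limit re-addition of sulfinate to the free C5 position of 13.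

Step 8
Reactants: 13 2-(methoxymethoxy)-3,6-bis[4-(methoxymethoxy)phenyl]cyclohexa-2,5-diene-1,4-dione
Product: 14 2-hydroxy-3,6-bis[4-(methoxymethoxy)phenyl]cyclohexa-2,5-diene-1,4-dione
Conditions: 1 M aq. HCl/THF (1:10), 0 °C → rt
Reagents that add atoms: none
Why: Acid-catalysed hydrolysis of a vinylogous methoxymethyl ester (the C2 oxygen is conjugated with the C4 carbonyl, so the hydroxyquinone is a good leaving group once protonated), which should be much faster than cleavage of the two aryl MOM ethers in dilute aqueous acid.

Step 9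
Reactants: 14 2-hydroxy-3,6-bis[4-(methoxymethoxy)phenyl]cyclohexa-2,5-diene-1,4-dione
Product: 15 2,5-bis[4-(methoxymethoxy)phenyl]-3,6-dioxocyclohexa-1,4-dien-1-yl acetate
Conditions: Ac2O (1.5 equiv), pyridine (2 equiv), CH2Cl2, 0 °C
Reagents that add atoms: acetic anhydride, CC(=O)OC(C)=O
Why: O-Acylation of the acidic hydroxyquinone (a vinylogous carboxylic acid) with acetic anhydride and pyridine, the standard esterification of hydroxyquinones; low temperature and short time should keep pyridine from adding to the free C5 position.

Step 10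
Reactants: 15 2,5-bis[4-(methoxymethoxy)phenyl]-3,6-dioxocyclohexa-1,4-dien-1-yl acetate
Product: 16 2,5-bis(4-hydroxyphenyl)-3,6-dioxocyclohexa-1,4-dien-1-yl acetate (neonambiquinone A)
Conditions: CF3CO2H/CH2Cl2 (1:4), 0 °C → rt; then H2O
Reagents that add atoms: none
Why: Acidolysis of aryl methoxymethyl ethers by trifluoroacetic acid (acetal cleavage through the methoxymethyl cation, hydrolysed on work-up) under non-nucleophilic, water-free conditions, so that the quinone enol acetate, a vinylogous anhydride, should survive.

**Compound list**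

1 | 4-hydroxyphenylpyruvic acid | O=C(O)C(=O)Cc1ccc(O)cc1 | starting material
2 | 4-hydroxy-3-(4-hydroxyphenyl)-2-oxobutanoic acid (racemic) | O=C(O)C(=O)C(CO)c1ccc(O)cc1 | intermediate (not isolated)
3 | 3-hydroxy-4-(4-hydroxyphenyl)furan-2(5H)-one | O=C1OCC(c2ccc(O)cc2)=C1O | intermediate
4 | 3-(methoxymethoxy)-4-[4-(methoxymethoxy)phenyl]furan-2(5H)-one | COCOC1=C(c2ccc(OCOC)cc2)COC1=O | intermediate
5 | 3-(methoxymethoxy)-4-[4-(methoxymethoxy)phenyl]-5-(phenylsulfanyl)furan-2(5H)-one (racemic) | COCOC1=C(c2ccc(OCOC)cc2)C(Sc2ccccc2)OC1=O | intermediate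
6 | 3-(methoxymethoxy)-4-[4-(methoxymethoxy)phenyl]-5-(phenylsulfinyl)furan-2(5H)-one (diastereomer mixture, racemic) | COCOC1=C(c2ccc(OCOC)cc2)C(S(=O)c2ccccc2)OC1=O | intermediate (not isolated)
7 | 3-(methoxymethoxy)-4-[4-(methoxymethoxy)phenyl]-5-(phenylsulfonyl)furan-2(5H)-one (racemic) | COCOC1=C(c2ccc(OCOC)cc2)C(S(=O)(=O)c2ccccc2)OC1=O | intermediate
8 | 1-bromo-4-(methoxymethoxy)benzene | COCOc1ccc(Br)cc1 | starting material
9 | 1-(methoxymethoxy)-4-[(phenylsulfonyl)methyl]benzene | COCOc1ccc(CS(=O)(=O)c2ccccc2)cc1 | intermediate
10 | N,N-dimethyl-2-[4-(methoxymethoxy)phenyl]-2-(phenylsulfonyl)ethan-1-amine (racemic) | CN(C)CC(c1ccc(OCOC)cc1)S(=O)(=O)c1ccccc1 | intermediate (not isolated)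
11 | 1-(methoxymethoxy)-4-[1-(phenylsulfonyl)ethenyl]benzene | C=C(c1ccc(OCOC)cc1)S(=O)(=O)c1ccccc1 | intermediate
12 | 2-(methoxymethoxy)-3,6-bis[4-(methoxymethoxy)phenyl]-6-(phenylsulfonyl)cyclohex-2-ene-1,4-dione (racemic) | COCOC1=C(c2ccc(OCOC)cc2)C(=O)CC(c2ccc(OCOC)cc2)(S(=O)(=O)c2ccccc2)C1=O | intermediate (not isolated)
13 | 2-(methoxymethoxy)-3,6-bis[4-(methoxymethoxy)phenyl]cyclohexa-2,5-diene-1,4-dione | COCOC1=C(c2ccc(OCOC)cc2)C(=O)C=C(c2ccc(OCOC)cc2)C1=O | intermediate
14 | 2-hydroxy-3,6-bis[4-(methoxymethoxy)phenyl]cyclohexa-2,5-diene-1,4-dione | OC1=C(c2ccc(OCOC)cc2)C(=O)C=C(c2ccc(OCOC)cc2)C1=O | intermediate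
15 | 2,5-bis[4-(methoxymethoxy)phenyl]-3,6-dioxocyclohexa-1,4-dien-1-yl acetate | CC(=O)OC1=C(c2ccc(OCOC)cc2)C(=O)C=C(c2ccc(OCOC)cc2)C1=O | intermediate
16 | 2,5-bis(4-hydroxyphenyl)-3,6-dioxocyclohexa-1,4-dien-1-yl acetate (neonambiquinone A) | CC(=O)OC1=C(c2ccc(O)cc2)C(=O)C=C(c2ccc(O)cc2)C1=O | target

**Step count and risks**

Total: 10 steps. Longest linear sequence: 8 steps (1, 2, 3, 4, 7, 8, 9, 10); the acceptor branch is steps 5 and 6.

Steps most likely to fail:

Step 7 (key annulation). The tertiary carbanion formed by the Michael addition may fail to close onto the lactone carbonyl and add to further vinyl sulfone instead (oligomerisation), or liberated sulfinate or tert-butoxide may add to the product quinone at its free position. The fallback uses known chemistry (cross-coupling, then hydroxylation of the quinone), sets out from 8 and comes back at 14. Double Suzuki–Miyaura coupling of 8 (2.2 equiv) with commercial 2,5-dimethoxy-1,4-phenylenediboronic acid (Pd(PPh3)4, K2CO3, dioxane/H2O, 90 °C) should give 1,4-dimethoxy-2,5-bis[4-(methoxymethoxy)phenyl]benzene F1. Oxidative demethylation with (NH4)2Ce(NO3)6 (MeCN/H2O, 0 °C) should give 2,5-bis[4-(methoxymethoxy)phenyl]cyclohexa-2,5-diene-1,4-dione F2. Nucleophilic (Weitz–Scheffer) mono-epoxidation with H2O2 and catalytic Na2CO3 (THF/H2O, 0 °C) should give 1,4-bis[4-(methoxymethoxy)phenyl]-7-oxabicyclo[4.1.0]hept-3-ene-2,5-dione F3. Base-induced opening of the epoxide by removal of its ring hydrogen (NaOH, 1.1 equiv, THF/H2O, 0 °C; then HCl) should place the hydroxyl next to the aryl-bearing carbon and give 14, from which steps 9 and 10 follow unchanged.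

Step 3 (C5 sulfenylation). Sulfenylation may occur at the α-carbon C3 of the dienolate, or a second sulfenylation at C5 may follow proton exchange between product and dienolate. The fallback sets out from 4 and comes back at 7. Radical bromination at the allylic, oxygen-bearing C5 (N-bromosuccinimide, cat. AIBN, PhCF3, 80 °C; Wohl–Ziegler) should give 5-bromo-3-(methoxymethoxy)-4-[4-(methoxymethoxy)phenyl]furan-2(5H)-one F4. S-Alkylation of PhSO2Na by this activated bromide (DMF, rt) should give 7 directly, which also makes step 4 unnecessary.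

Step 10 (final deprotection). The enol acetate may be lost by acyl exchange or hydrolysis in the acid, or the released methoxymethyl cation may attack the electron-rich phenol rings. The fallback sets out from 15 and comes back at 16, doing the deprotection at the hydroquinone level where the acetate is an ordinary aryl ester. Reduction with Na2S2O4 (EtOAc/H2O, rt) should give 3,6-dihydroxy-2,5-bis[4-(methoxymethoxy)phenyl]phenyl acetate F5. CF3CO2H/CH2Cl2 (0 °C), then water, should give 3,6-dihydroxy-2,5-bis(4-hydroxyphenyl)phenyl acetate F6. Oxidation with Ag2O (Et2O, rt) should return the quinone 16.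

**Further compounds**

F1 | step 7 | 1,4-dimethoxy-2,5-bis[4-(methoxymethoxy)phenyl]benzene | COc1cc(-c2ccc(OCOC)cc2)c(OC)cc1-c1ccc(OCOC)cc1
F2 | step 7 | 2,5-bis[4-(methoxymethoxy)phenyl]cyclohexa-2,5-diene-1,4-dione | O=C1C=C(c2ccc(OCOC)cc2)C(=O)C=C1c1ccc(OCOC)cc1
F3 | step 7 | 1,4-bis[4-(methoxymethoxy)phenyl]-7-oxabicyclo[4.1.0]hept-3-ene-2,5-dione (racemic) | O=C1C=C(c2ccc(OCOC)cc2)C(=O)C2OC12c1ccc(OCOC)cc1
F4 | step 3 | 5-bromo-3-(methoxymethoxy)-4-[4-(methoxymethoxy)phenyl]furan-2(5H)-one (racemic) | COCOC1=C(c2ccc(OCOC)cc2)C(Br)OC1=O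
F5 | step 10 | 3,6-dihydroxy-2,5-bis[4-(methoxymethoxy)phenyl]phenyl acetate | CC(=O)Oc1c(-c2ccc(OCOC)cc2)c(O)cc(-c2ccc(OCOC)cc2)c1O
F6 | step 10 | 3,6-dihydroxy-2,5-bis(4-hydroxyphenyl)phenyl acetate | CC(=O)Oc1c(-c2ccc(O)cc2)c(O)cc(-c2ccc(O)cc2)c1O
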